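**Plan**

- Retrosynthesis: in ring A (tetrahydrofuran O1, C2 to C5) the C4–OH bond and the CH2–aryl bond of the C4 benzyl group are cut, and the C5 methylene is traced back to a lactone carbonyl. The resulting α-methylene lactone is cut at C2–C3 and O1–C5 into a dihydrobenzofuran-5-carbaldehyde and a γ-substituted 2-(methoxycarbonyl)allylboronate.
- Ring B (dihydrobenzofuran, primed locants) is cut at C2′–C3′ to an aryldiazoacetate, assembled from an iodophenol, a benzylic alcohol and ethyl diazoacetate.
- Forward: ring B closes first by carbenoid C–H insertion and the C5′ bromide becomes the aldehyde. Ring A then closes as a lactone in the allylboration, C4 receives benzyl and hydroxyl, the lactone is reduced to the ether and the benzyl groups are removed.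
- Enabling feature: ring A has its C2 aryl and C3 hydroxymethyl groups cis and an O1–C5 link next to a fully substituted C4. This is the imprint of a chair allylboration by a boronate whose γ-substituent is cis to CH2B, followed by capture of the ester (syn C2/C3, lactone O1–C5, exocyclic C4=CH2).
- Stereochemistry: C2′/C3′ (cis) from a chiral dirhodium carboxylate; C2 from a chiral phosphoric acid; C3 from the boronate geometry; C4 from enolate hydroxylation on the face away from the cis C2/C3 groups.

Key step: step 11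

Assumption: the SMILES is read as (2R,3R,4S) in ring A with C2/C3 cis and (2′R,3′R) in ring B with C2′/C3′ cis; the route is built for this isomer.

Assumption: the facial sense of Rh2(S-PTTL)4 (step 4) and of (R)-TRIP (step 11) is taken from the accepted models for these catalyst families; should either give the opposite sense, its mirror-image catalyst is used with no other change.

Abbreviations and locants:
- BMP = 4-(benzyloxy)-3-methoxyphenyl.
- DHB = (2R,3R)-3-[(benzyloxy)methyl]-2-BMP-7-methoxy-2,3-dihydro-1-benzofuran-5-yl.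
- Bpin = 4,4,5,5-tetramethyl-1,3,2-dioxaborolan-2-yl.
- TRIP = 3,3′-bis(2,4,6-triisopropylphenyl)-1,1′-binaphthyl-2,2′-diyl hydrogen phosphate.
- Rh2(S-PTTL)4 = dirhodium tetrakis[N-phthaloyl-(S)-tert-leucinate].
- DIAD = diisopropyl azodicarboxylate; DABCO = 1,4-diazabicyclo[2.2.2]octane.
- In the Why lines ring A is numbered as in the target (O1, C2 aryl-bearing, C3, C4 quaternary, C5); systematic names of the lactones carry their own locants.

**Route**

Step 1
Reactants: 1 4-bromo-2-methoxyphenol
Product: 2 4-bromo-2-iodo-6-methoxyphenol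
Conditions: I2, NaHCO3, THF/H2O, 0 °C → rt
Reagents that add atoms: iodine, II
Why: Electrophilic aromatic iodination of the phenol under mildly basic conditions goes ortho to oxygen because the para position carries bromine, so only C6 should be iodinated.

Step 2
Reactants: 2 4-bromo-2-iodo-6-methoxyphenol; 3 [4-(benzyloxy)-3-methoxyphenyl]methanol
Product: 4 1-(benzyloxy)-4-[(4-bromo-2-iodo-6-methoxyphenoxy)methyl]-2-methoxybenzene
Conditions: PPh3, DIAD, THF, 0 °C → rt
Reagents that add atoms: none
Why: Mitsunobu etherification joins the acidic dihalophenol to the primary benzylic alcohol under neutral conditions that leave both carbon–halogen bonds untouched.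

Step 3
Reactants: 4 1-(benzyloxy)-4-[(4-bromo-2-iodo-6-methoxyphenoxy)methyl]-2-methoxybenzene; 5 ethyl diazoacetate
Product: 6 ethyl 2-{2-[(BMP)methoxy]-5-bromo-3-methoxyphenyl}-2-diazoacetate
Conditions: Pd(PPh3)4 (5 mol %), Ag2CO3 (0.5 equiv), Et3N, toluene, rt
Reagents that add atoms: none
Why: Palladium-catalysed cross-coupling of an aryl iodide with the C–H bond of ethyl diazoacetate keeps the diazo group, and zerovalent palladium inserts into the C–I bond at room temperature while the C–Br bond stays intact.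

Step 4
Reactants: 6 ethyl 2-{2-[(BMP)methoxy]-5-bromo-3-methoxyphenyl}-2-diazoacetate
Product: 7 ethyl (2R,3S)-2-BMP-5-bromo-7-methoxy-2,3-dihydro-1-benzofuran-3-carboxylate (2,3-cis)
Conditions: Rh2(S-PTTL)4 (2 mol %), toluene, −78 °C
Reagents that add atoms: none
Why: Intramolecular 1,5 C–H insertion of the donor/acceptor rhodium carbenoid into the ether methylene, which is activated by oxygen and the electron-rich arene, closes ring B through a concerted hydride-transfer-like transition state in which the chiral carboxylate wall selects one enantiotopic benzylic hydrogen and should give the kinetic cis C2′/C3′ product at low temperature.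

Step 5
Reactants: 7 ethyl (2R,3S)-2-BMP-5-bromo-7-methoxy-2,3-dihydro-1-benzofuran-3-carboxylate
Product: 8 [(2R,3R)-2-BMP-5-bromo-7-methoxy-2,3-dihydro-1-benzofuran-3-yl]methanol
Conditions: i-Bu2AlH, CH2Cl2, −78 → 0 °C; aq. Rochelle salt
Reagents that add atoms: none
Why: Hydride reduction of the ester by a Lewis acidic and non-basic aluminium hydride should give the primary alcohol without enolising C3′, so the cis relationship is kept.

Step 6
Reactants: 8 [(2R,3R)-2-BMP-5-bromo-7-methoxy-2,3-dihydro-1-benzofuran-3-yl]methanol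
Product: 9 (2R,3R)-3-[(benzyloxy)methyl]-2-BMP-5-bromo-7-methoxy-2,3-dihydro-1-benzofuran
Conditions: NaH, BnBr, n-Bu4NI (cat.), THF/DMF, 0 °C → rt
Reagents that add atoms: benzyl bromide, BrCc1ccccc1
Why: Williamson ether synthesis on the primary alkoxide is safe here because no acidic C–H remains next to the two stereocentres.

Step 7
Reactants: 9 (2R,3R)-3-[(benzyloxy)methyl]-2-BMP-5-bromo-7-methoxy-2,3-dihydro-1-benzofuran
Product: 11 (2R,3R)-3-[(benzyloxy)methyl]-2-BMP-7-methoxy-2,3-dihydro-1-benzofuran-5-carbaldehyde, via aryllithium 10 (not isolated)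
Conditions: n-BuLi, THF, −78 °C; DMF, −78 → 0 °C; H2O
Reagents that add atoms: N,N-dimethylformamide, CN(C)C=O
Why: Bromine–lithium exchange at −78 °C is faster than any deprotonation, and formylation of the aryllithium with DMF should give the aldehyde on hydrolysis of the hemiaminal alkoxide.

Step 8
Reactants: 12 2-(benzyloxy)acetaldehyde; 13 methyl acrylate
Product: 14 methyl 4-(benzyloxy)-3-hydroxy-2-methylidenebutanoate (racemic)
Conditions: DABCO (0.5 equiv), excess methyl acrylate as solvent, rt
Reagents that add atoms: none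
Why: Morita–Baylis–Hillman reaction, which α-alkoxy aldehydes undergo readily, gives the adduct whose racemic carbinol centre is erased two steps later.

Step 9
Reactants: 14 methyl 4-(benzyloxy)-3-hydroxy-2-methylidenebutanoate
Product: 15 methyl 3-acetoxy-4-(benzyloxy)-2-methylidenebutanoate (racemic)
Conditions: Ac2O, pyridine, DMAP (cat.), CH2Cl2, 0 °C → rt
Reagents that add atoms: acetic anhydride, CC(=O)OC(C)=O
Why: Nucleophilic-catalysed acylation turns the allylic alcohol into the leaving group needed for allylic substitution.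

Step 10
Reactants: 15 methyl 3-acetoxy-4-(benzyloxy)-2-methylidenebutanoate; 16 bis(pinacolato)diboron
Product: 17 methyl (E)-4-(benzyloxy)-2-[(Bpin)methyl]but-2-enoate
Conditions: CuCl (10 mol %), LiCl, KOAc, DMF, rt
Reagents that add atoms: none
Why: Copper-catalysed SN2′ borylation of the Morita–Baylis–Hillman acetate by a boryl copper species should place the CH2OBn group trans to the ester and thus cis to CH2B, as is general for allylic substitution of such acrylate acetates.

Step 11
Reactants: 11 (2R,3R)-3-[(benzyloxy)methyl]-2-BMP-7-methoxy-2,3-dihydro-1-benzofuran-5-carbaldehyde; 17 methyl (E)-4-(benzyloxy)-2-[(Bpin)methyl]but-2-enoate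
Product: 19 (4R,5R)-4-[(benzyloxy)methyl]-5-(DHB)-3-methylideneoxolan-2-one (4,5-cis), via syn-borate 18 (not isolated)
Conditions: (R)-TRIP (10 mol %), 4 Å MS, toluene, −20 °C → rt
Reagents that add atoms: none
Why: The phosphoric acid hydrogen-bonds to a pinacol oxygen of 17 and to the formyl C–H of 11 while the aldehyde oxygen binds boron, so that C2–C3 forms through a closed six-membered chair (Zimmerman–Traxler) transition state and gives borate 18. The closest known reaction types are the chiral phosphoric acid-catalysed allyl- and crotylboration of aryl aldehydes with pinacol boronates and the allylboration–lactonisation of aldehydes with 2-(alkoxycarbonyl)allylboronates. Ring A closes when the borate oxygen of 18 attacks the neighbouring methyl ester in a 5-exo-trig acyl substitution that makes O1–C5 and expels the methoxide on boron. C2 is set by the catalyst, whose binaphthyl pocket should expose the Re face of the aldehyde, and C3 is set relative to C2 by the (E)-geometry of 17, because the CH2OBn group cis to CH2B must sit axial in the chair with the aryl group equatorial, which gives the syn adduct and hence the cis lactone. The step needs face selectivity on an aldehyde whose own stereocentres are remote and exert no bias, so the catalyst alone decides, and it needs the syn relationship to survive, which the weak acid, the non-polar solvent and the low temperature secure by not ionising the electron-rich benzylic C–O bond.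

Step 12
Reactants: 1 4-bromo-2-methoxyphenol
Product: 20 1-(benzyloxy)-4-bromo-2-methoxybenzene
Conditions: BnBr, K2CO3, DMF, rt
Reagents that add atoms: benzyl bromide, BrCc1ccccc1
Why: Williamson etherification of the phenol gives the aryl bromide needed for the Grignard reagent.

Step 13
Reactants: 19 (4R,5R)-4-[(benzyloxy)methyl]-5-(DHB)-3-methylideneoxolan-2-one; 20 1-(benzyloxy)-4-bromo-2-methoxybenzene
Product: 22 (4R,5R)-3-[(BMP)methyl]-4-[(benzyloxy)methyl]-5-(DHB)oxolan-2-one (C3 epimers), via Grignard reagent 21 (not isolated)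
Conditions: Mg, THF, rt; then CuI (20 mol %), 19, THF, −40 → −20 °C; H2O
Reagents that add atoms: none
Why: Copper-catalysed conjugate addition of the aryl Grignard reagent to the exocyclic enoate forms the CH2–aryl bond, and the α-centre formed on protonation is of no consequence because it is re-enolised in the next step.

Step 14
Reactants: 22 (4R,5R)-3-[(BMP)methyl]-4-[(benzyloxy)methyl]-5-(DHB)oxolan-2-one
Product: 24 (3S,4R,5R)-3-[(BMP)methyl]-4-[(benzyloxy)methyl]-5-(DHB)-3-hydroxyoxolan-2-one, via sodium enolate 23 (not isolated)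
Conditions: NaN(SiMe3)2, THF, −78 °C; 2-(phenylsulfonyl)-3-phenyloxaziridine, −78 °C; AcOH
Reagents that add atoms: 2-(phenylsulfonyl)-3-phenyloxaziridine, O=S(=O)(N1OC1c1ccccc1)c1ccccc1
Why: Enolate oxidation with the Davis oxaziridine should occur on the face of the planar enolate opposite the cis C3 CH2OBn and C2 aryl groups, which places the hydroxyl trans and the benzyl group cis to them and so sets C4.

Step 15
Reactants: 24 (3S,4R,5R)-3-[(BMP)methyl]-4-[(benzyloxy)methyl]-5-(DHB)-3-hydroxyoxolan-2-one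
Product: 25 (3S,4R,5R)-3-[(BMP)methyl]-4-[(benzyloxy)methyl]-5-(DHB)oxolane-2,3-diol (C2 anomers)
Conditions: i-Bu2AlH, CH2Cl2, −78 °C; aq. Rochelle salt
Reagents that add atoms: none
Why: Partial reduction of the lactone at −78 °C stops at the aluminium hemiacetal, which should give the lactol on work-up.

Step 16
Reactants: 25 (3S,4R,5R)-3-[(BMP)methyl]-4-[(benzyloxy)methyl]-5-(DHB)oxolane-2,3-diol
Product: 26 (3S,4R,5R)-3-[(BMP)methyl]-4-[(benzyloxy)methyl]-5-(DHB)oxolan-3-ol
Conditions: Et3SiH, BF3·OEt2, CH2Cl2, −78 → −50 °C; aq. NaHCO3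
Reagents that add atoms: none
Why: Ionic hydrogenation of the lactol, in which BF3·OEt2 generates the cyclic oxocarbenium ion at C5 and Et3SiH reduces it, is run cold so that the benzylic C–O bonds at C2 and C2′ are not ionised.

Step 17
Reactants: 26 (3S,4R,5R)-3-[(BMP)methyl]-4-[(benzyloxy)methyl]-5-(DHB)oxolan-3-ol
Product: 27 (3S,4R,5R)-4-(hydroxymethyl)-3-[(4-hydroxy-3-methoxyphenyl)methyl]-5-[(2R,3R)-2-(4-hydroxy-3-methoxyphenyl)-3-(hydroxymethyl)-7-methoxy-2,3-dihydro-1-benzofuran-5-yl]oxolan-3-ol
Conditions: H2 (1 atm), 10% Pd/C, EtOAc/EtOH, rt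
Reagents that add atoms: none
Why: Catalytic hydrogenolysis should cleave the four O-benzyl groups under neutral conditions at one atmosphere, where the cyclic benzylic ethers of rings A and B react far more slowly.

**Compound list**

1 | 4-bromo-2-methoxyphenol | COc1cc(Br)ccc1O | starting material
2 | 4-bromo-2-iodo-6-methoxyphenol | COc1cc(Br)cc(I)c1O | intermediate
3 | [4-(benzyloxy)-3-methoxyphenyl]methanol | COc1cc(CO)ccc1OCc1ccccc1 | starting material
4 | 1-(benzyloxy)-4-[(4-bromo-2-iodo-6-methoxyphenoxy)methyl]-2-methoxybenzene | COc1cc(COc2c(I)cc(Br)cc2OC)ccc1OCc1ccccc1 | intermediate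
5 | ethyl diazoacetate | CCOC(=O)C=[N+]=[N-] | starting material
6 | ethyl 2-{2-[(BMP)methoxy]-5-bromo-3-methoxyphenyl}-2-diazoacetate | CCOC(=O)C(=[N+]=[N-])c1cc(Br)cc(OC)c1OCc1ccc(OCc2ccccc2)c(OC)c1 | intermediate
7 | ethyl (2R,3S)-2-BMP-5-bromo-7-methoxy-2,3-dihydro-1-benzofuran-3-carboxylate (cis) | Brc1cc(OC)c2c(c1)[C@H](C(=O)OCC)[C@H](c1ccc(OCc3ccccc3)c(OC)c1)O2 | intermediate
8 | [(2R,3R)-2-BMP-5-bromo-7-methoxy-2,3-dihydro-1-benzofuran-3-yl]methanol | Brc1cc(OC)c2c(c1)[C@H](CO)[C@H](c1ccc(OCc3ccccc3)c(OC)c1)O2 | intermediate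
9 | (2R,3R)-3-[(benzyloxy)methyl]-2-BMP-5-bromo-7-methoxy-2,3-dihydro-1-benzofuran | Brc1cc(OC)c2c(c1)[C@H](COCc1ccccc1)[C@H](c1ccc(OCc3ccccc3)c(OC)c1)O2 | intermediate
10 | 5-lithio derivative of 9 (aryllithium, not isolated) | [Li]c1cc(OC)c2c(c1)[C@H](COCc1ccccc1)[C@H](c1ccc(OCc3ccccc3)c(OC)c1)O2 | intermediate
11 | (2R,3R)-3-[(benzyloxy)methyl]-2-BMP-7-methoxy-2,3-dihydro-1-benzofuran-5-carbaldehyde | O=Cc1cc(OC)c2c(c1)[C@H](COCc1ccccc1)[C@H](c1ccc(OCc3ccccc3)c(OC)c1)O2 | intermediate
12 | 2-(benzyloxy)acetaldehyde | O=CCOCc1ccccc1 | starting material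
13 | methyl acrylate | C=CC(=O)OC | starting material
14 | methyl 4-(benzyloxy)-3-hydroxy-2-methylidenebutanoate (racemic) | C=C(C(=O)OC)C(O)COCc1ccccc1 | intermediate
15 | methyl 3-acetoxy-4-(benzyloxy)-2-methylidenebutanoate (racemic) | C=C(C(=O)OC)C(OC(C)=O)COCc1ccccc1 | intermediate
16 | bis(pinacolato)diboron | CC1(C)OB(OC1(C)C)B1OC(C)(C)C(C)(C)O1 | starting material
17 | methyl (E)-4-(benzyloxy)-2-[(Bpin)methyl]but-2-enoate | COC(=O)/C(CB1OC(C)(C)C(C)(C)O1)=C/COCc1ccccc1 | intermediate
18 | methyl (3R,4R)-3-[(benzyloxy)methyl]-4-(DHB)-2-methylidene-4-[(Bpin)oxy]butanoate (syn-borate, not isolated) | C=C(C(=O)OC)[C@H](COCc1ccccc1)[C@@H](OB1OC(C)(C)C(C)(C)O1)c1cc(OC)c2c(c1)[C@H](COCc1ccccc1)[C@H](c1ccc(OCc3ccccc3)c(OC)c1)O2 | intermediate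
19 | (4R,5R)-4-[(benzyloxy)methyl]-5-(DHB)-3-methylideneoxolan-2-one (cis) | C=C1C(=O)O[C@@H](c2cc(OC)c3c(c2)[C@H](COCc2ccccc2)[C@H](c2ccc(OCc4ccccc4)c(OC)c2)O3)[C@H]1COCc1ccccc1 | intermediate
20 | 1-(benzyloxy)-4-bromo-2-methoxybenzene | COc1cc(Br)ccc1OCc1ccccc1 | intermediate
21 | [4-(benzyloxy)-3-methoxyphenyl]magnesium bromide (not isolated) | COc1cc([Mg]Br)ccc1OCc1ccccc1 | intermediate
22 | (4R,5R)-3-[(BMP)methyl]-4-[(benzyloxy)methyl]-5-(DHB)oxolan-2-one (C3 epimers) | O=C1O[C@@H](c2cc(OC)c3c(c2)[C@H](COCc2ccccc2)[C@H](c2ccc(OCc4ccccc4)c(OC)c2)O3)[C@@H](COCc2ccccc2)C1Cc1ccc(OCc2ccccc2)c(OC)c1 | intermediate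
23 | sodium enolate of 22 (not isolated) | [Na+].[O-]C1=C(Cc2ccc(OCc3ccccc3)c(OC)c2)[C@H](COCc2ccccc2)[C@H](c2cc(OC)c3c(c2)[C@H](COCc2ccccc2)[C@H](c2ccc(OCc4ccccc4)c(OC)c2)O3)O1 | intermediate
24 | (3S,4R,5R)-3-[(BMP)methyl]-4-[(benzyloxy)methyl]-5-(DHB)-3-hydroxyoxolan-2-one | O=C1O[C@@H](c2cc(OC)c3c(c2)[C@H](COCc2ccccc2)[C@H](c2ccc(OCc4ccccc4)c(OC)c2)O3)[C@@H](COCc2ccccc2)[C@@]1(O)Cc1ccc(OCc2ccccc2)c(OC)c1 | intermediate
25 | (3S,4R,5R)-3-[(BMP)methyl]-4-[(benzyloxy)methyl]-5-(DHB)oxolane-2,3-diol (C2 anomers) | OC1O[C@@H](c2cc(OC)c3c(c2)[C@H](COCc2ccccc2)[C@H](c2ccc(OCc4ccccc4)c(OC)c2)O3)[C@@H](COCc2ccccc2)[C@@]1(O)Cc1ccc(OCc2ccccc2)c(OC)c1 | intermediate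
26 | (3S,4R,5R)-3-[(BMP)methyl]-4-[(benzyloxy)methyl]-5-(DHB)oxolan-3-ol | COc1cc(C[C@@]2(O)CO[C@@H](c3cc(OC)c4c(c3)[C@H](COCc3ccccc3)[C@H](c3ccc(OCc5ccccc5)c(OC)c3)O4)[C@H]2COCc2ccccc2)ccc1OCc1ccccc1 | intermediate
27 | (3S,4R,5R)-4-(hydroxymethyl)-3-[(4-hydroxy-3-methoxyphenyl)methyl]-5-[(2R,3R)-2-(4-hydroxy-3-methoxyphenyl)-3-(hydroxymethyl)-7-methoxy-2,3-dihydro-1-benzofuran-5-yl]oxolan-3-ol | COc1cc(C[C@@]2(O)CO[C@@H](c3cc(OC)c4c(c3)[C@H](CO)[C@H](c3ccc(O)c(OC)c3)O4)[C@H]2CO)ccc1O | target

**Count and risks**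

Total step count: 17. Longest linear sequence: 13 steps (steps 1 to 7, 11, 13 to 17).

Steps most likely to fail:

1. Step 11. The ester-deactivated, γ-substituted boronate may add too slowly to the electron-rich aldehyde under the phosphoric acid. Face selection may be poor, or the syn relationship may be lost through acid-promoted ionisation at the benzylic borate. The fallback moves stereocontrol from the catalyst to a chiral ester on the boronate, which the lactonisation expels. It sets out from 12. 8-Phenylmenthol (enantiomer chosen for the required (4R,5R) configuration of 19) is acylated with acryloyl chloride to 8-phenylmenthyl prop-2-enoate F1. Its Morita–Baylis–Hillman reaction with 12 should give the 8-phenylmenthyl 4-(benzyloxy)-3-hydroxy-2-methylidenebutanoate F2, acetylation the 8-phenylmenthyl 3-acetoxy-4-(benzyloxy)-2-methylidenebutanoate F3, and CuCl-catalysed borylation with 16 the 8-phenylmenthyl (E)-4-(benzyloxy)-2-[(Bpin)methyl]but-2-enoate F4. Sc(OTf)3-catalysed allylboration of 11 with F4 at −78 °C is a Lewis acid-accelerated variant that keeps the chair stereospecificity. Lactonisation with loss of the auxiliary alcohol comes back to the route at 19.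

2. Step 16. The α-hydroxylated lactol may form its oxocarbenium ion only slowly, so that BF3·OEt2 has time to ionise the electron-rich benzylic C–O bonds (C2–O1 of ring A, C2′–O1′ of ring B), with epimerisation to the trans isomers or reductive ring opening. The fallback removes the carbonyl oxygen before C4 is functionalised, when the oxocarbenium ion is allyl-stabilised and forms readily at −78 °C. It sets out from 19. Reduction with i-Bu2AlH should give the (4R,5R)-4-[(benzyloxy)methyl]-5-(DHB)-3-methylideneoxolan-2-ol F5. Et3SiH/BF3·OEt2 at −78 °C should give the (2R,3R)-3-[(benzyloxy)methyl]-2-(DHB)-4-methylideneoxolane F6. Epoxidation with mCPBA buffered by NaHCO3, on the face opposite the cis C2/C3 substituents, should give the (3R,6R,7R)-7-[(benzyloxy)methyl]-6-(DHB)-1,5-dioxaspiro[2.4]heptane F7. CuI-catalysed opening of F7 at the epoxide CH2 by Grignard reagent 21 should give the tertiary alcohol and comes back to the route at 26.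

3. Step 3. Oxidative addition and coupling at the hindered, electron-rich aryl iodide may be sluggish, or the diazo group may be lost through palladium carbene formation. The fallback builds the diazo ester from a keto ester instead. It sets out from 4. Iodine–magnesium exchange with i-PrMgCl·LiCl, which leaves the bromide untouched, and acylation with diethyl oxalate should give ethyl 2-{2-[(BMP)methoxy]-5-bromo-3-methoxyphenyl}-2-oxoacetate F8. Condensation with 4-methylbenzenesulfonohydrazide should give the ethyl 2-{2-[(BMP)methoxy]-5-bromo-3-methoxyphenyl}-2-(tosylhydrazono)acetate F9. Treatment of F9 with DBU (Bamford–Stevens reaction) comes back to the route at 6.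

**Further compounds**

F1 | step 11 | 8-phenylmenthyl prop-2-enoate (one enantiomer; auxiliary drawn without its configuration in F1 to F4) | CC1CCC(C(C1)OC(=O)C=C)C(C)(C)c1ccccc1
F2 | step 11 | 8-phenylmenthyl 4-(benzyloxy)-3-hydroxy-2-methylidenebutanoate (carbinol epimers) | CC1CCC(C(C1)OC(=O)C(=C)C(O)COCc1ccccc1)C(C)(C)c1ccccc1
F3 | step 11 | 8-phenylmenthyl 3-acetoxy-4-(benzyloxy)-2-methylidenebutanoate (epimers) | CC1CCC(C(C1)OC(=O)C(=C)C(OC(C)=O)COCc1ccccc1)C(C)(C)c1ccccc1
F4 | step 11 | 8-phenylmenthyl (E)-4-(benzyloxy)-2-[(Bpin)methyl]but-2-enoate | CC1CCC(C(C1)OC(=O)/C(CB2OC(C)(C)C(C)(C)O2)=C/COCc2ccccc2)C(C)(C)c1ccccc1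
F5 | step 16 | (4R,5R)-4-[(benzyloxy)methyl]-5-(DHB)-3-methylideneoxolan-2-ol (anomers) | C=C1C(O)O[C@@H](c2cc(OC)c3c(c2)[C@H](COCc2ccccc2)[C@H](c2ccc(OCc4ccccc4)c(OC)c2)O3)[C@H]1COCc1ccccc1
F6 | step 16 | (2R,3R)-3-[(benzyloxy)methyl]-2-(DHB)-4-methylideneoxolane | C=C1CO[C@@H](c2cc(OC)c3c(c2)[C@H](COCc2ccccc2)[C@H](c2ccc(OCc4ccccc4)c(OC)c2)O3)[C@H]1COCc1ccccc1
F7 | step 16 | (3R,6R,7R)-7-[(benzyloxy)methyl]-6-(DHB)-1,5-dioxaspiro[2.4]heptane | C1O[C@@]12CO[C@@H](c3cc(OC)c4c(c3)[C@H](COCc3ccccc3)[C@H](c3ccc(OCc5ccccc5)c(OC)c3)O4)[C@H]2COCc1ccccc1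
F8 | step 3 | ethyl 2-{2-[(BMP)methoxy]-5-bromo-3-methoxyphenyl}-2-oxoacetate | CCOC(=O)C(=O)c1cc(Br)cc(OC)c1OCc1ccc(OCc2ccccc2)c(OC)c1
F9 | step 3 | ethyl 2-{2-[(BMP)methoxy]-5-bromo-3-methoxyphenyl}-2-(tosylhydrazono)acetate | CCOC(=O)C(=NNS(=O)(=O)c1ccc(C)cc1)c1cc(Br)cc(OC)c1OCc1ccc(OCc2ccccc2)c(OC)c1
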